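**Assumption:** the SMILES encodes the (2S)-flavanone (checked by CIP analysis: O1 > phenyl > C3 > H), and that enantiomer is made.

## Retrosynthetic overview

1. Last bond, C8–CH2Ar: Zn(II)-mediated ortho-hydroxybenzylation of the 6-substituted (2S)-flavanone, where C8 is the only free A-ring carbon.
2. Before that, C6–CH2Ar: benzylation ortho to the chelated 5-OH of (2S)-7-O-benzylpinocembrin with the pre-assembled tris-phenol benzylic alcohol. The 7-O-benzyl group makes C6 and C8 different and is then hydrogenolysed.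
3. Key disconnection, pyranone C4–C3: an NHC-generated acyl anion of an ortho-alkoxybenzaldehyde displaces a primary halide intramolecularly (carbonyl carbon + C–X carbon, both natively electrophilic). C2 is set just before by Mitsunobu inversion of (R)-3-chloro-1-phenylpropan-1-ol.
4. Side chain: two iterative tosylhydrazone/boronic acid reductive couplings from salicylaldehyde and (3-formyl-4-hydroxyphenyl)boronic acid, then NaBH4.
5. Ring order: all benzene rings are bought; the only ring formed is the pyranone C ring (step 3), fused onto the phloroglucinaldehyde A ring.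

## Route

Step 1
Reactants: 1 phloroglucinaldehyde (2,4,6-trihydroxybenzaldehyde)
Product: 2 benzyl ether 4-(benzyloxy)-2,6-dihydroxybenzaldehyde
Conditions: BnBr (1.0 equiv), NaHCO3 (1.1 equiv), DMF, 40 °C
Reagents that add atoms: benzyl bromide, BrCc1ccccc1
Why: Williamson etherification in which one equivalent of weak base ionises only the non-chelated 4-OH (para to CHO, the most acidic phenol), while both ortho OH groups stay hydrogen-bonded to the aldehyde.

Step 2
Reactants: 2 benzyl ether 4-(benzyloxy)-2,6-dihydroxybenzaldehyde; 3 (R)-3-chloro-1-phenylpropan-1-ol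
Product: 4 aryl ether 4-(benzyloxy)-2-[(1S)-3-chloro-1-phenylpropoxy]-6-hydroxybenzaldehyde
Conditions: PPh3, DIAD, THF, 0 °C → rt (1.0 equiv of 3)
Reagents that add atoms: none
Why: Mitsunobu etherification of the C2-symmetric bis-phenol gives one mono-ether (the remaining OH is then strongly chelated), and SN2 attack on the benzylic oxyphosphonium inverts (R) to (S), which sets the future C2 stereocentre.

Step 3
Reactants: 4 aryl ether 4-(benzyloxy)-2-[(1S)-3-chloro-1-phenylpropoxy]-6-hydroxybenzaldehyde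
Product: 6 (2S)-7-(benzyloxy)-5-hydroxy-2-phenylchroman-4-one, via primary iodide 5 (not isolated)
Conditions: NaI (1.5 equiv), MeCN, 70 °C; then 2-(pentafluorophenyl)-6,7-dihydro-5H-pyrrolo[2,1-c][1,2,4]triazol-2-ium BF4 (20 mol %), iPr2NEt (2 equiv), MeCN (0.02 M), 50 °C
Reagents that add atoms: none
Why: After Finkelstein exchange the carbene turns the H-bond-activated aldehyde carbon into a catalyst-bound acyl anion equivalent that alkylates the primary iodide in a 6-exo-tet SN2 (NHC-catalysed umpolung alkylation of aldehydes, the known chroman-4-one closure of 2-(2-haloethoxy)benzaldehydes), forming C4–C3 without touching the ether stereocentre, which becomes (2S).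

Step 4
Reactants: 7 salicylaldehyde (2-hydroxybenzaldehyde); 8 (3-formyl-4-hydroxyphenyl)boronic acid
Product: 10 bis-phenol aldehyde 2-hydroxy-5-[(2-hydroxyphenyl)methyl]benzaldehyde, via tosylhydrazone 9 (not isolated)
Conditions: TsNHNH2 (1.0 equiv), 1,4-dioxane, 80 °C; then 8 (1.5 equiv), K2CO3 (4 equiv), 110 °C
Reagents that add atoms: none
Why: Barluenga–Valdés metal-free reductive coupling (base-induced Bamford–Stevens loss of sulfinate, C–B bond formation with 1,2-aryl shift and N2 loss, then protodeboronation) joins the former aldehyde carbon exactly to the boron-bearing carbon, para to the OH of the new ring, with no ortho/para mixture and with the formyl group of 8 kept for the next round.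

Step 5
Reactants: 10 bis-phenol aldehyde 2-hydroxy-5-[(2-hydroxyphenyl)methyl]benzaldehyde; 8 (3-formyl-4-hydroxyphenyl)boronic acid
Product: 12 tris-phenol aldehyde 2-hydroxy-5-({2-hydroxy-5-[(2-hydroxyphenyl)methyl]phenyl}methyl)benzaldehyde, via tosylhydrazone 11 (not isolated)
Conditions: TsNHNH2 (1.0 equiv), 1,4-dioxane, 80 °C; then 8 (1.5 equiv), K2CO3 (5 equiv), 110 °C
Reagents that add atoms: none
Why: A second round of the same Barluenga–Valdés reductive coupling converts the CHO of 10 into the next CH2 bridge, again regiospecifically at the ipso carbon of the boronic acid.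

Step 6
Reactants: 12 tris-phenol aldehyde 2-hydroxy-5-({2-hydroxy-5-[(2-hydroxyphenyl)methyl]phenyl}methyl)benzaldehyde
Product: 13 tris-phenol benzylic alcohol 2-(hydroxymethyl)-4-({2-hydroxy-5-[(2-hydroxyphenyl)methyl]phenyl}methyl)phenol
Conditions: NaBH4, MeOH/THF, 0 °C
Reagents that add atoms: none
Why: Hydride reduction of the aryl aldehyde gives the o-hydroxybenzyl alcohol that serves as the o-quinone methide precursor.

Step 7
Reactants: 6 (2S)-7-(benzyloxy)-5-hydroxy-2-phenylchroman-4-one; 13 tris-phenol benzylic alcohol 2-(hydroxymethyl)-4-({2-hydroxy-5-[(2-hydroxyphenyl)methyl]phenyl}methyl)phenol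
Product: 15 (2S)-7-(benzyloxy)-5-hydroxy-6-{[2-hydroxy-5-({2-hydroxy-5-[(2-hydroxyphenyl)methyl]phenyl}methyl)phenyl]methyl}-2-phenylchroman-4-one, via o-quinone methide 14 (not isolated)
Conditions: ZnCl2 (2.5 equiv), 1,4-dioxane, 80 °C, 13 (1.2 equiv) added slowly
Reagents that add atoms: none
Why: In this Zn(II)-mediated Friedel–Crafts ortho-hydroxybenzylation the metal bridges the chelated 5-O of 6 and the electrophile, so the bond forms ortho to the only free phenol (C6, the site also taken by halogenation of 5-hydroxy-7-alkoxyflavonoids) rather than at C8 between two ether oxygens or on the less electron-rich chain phenols, and C2 is not involved.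

Step 8
Reactants: 15 (2S)-7-(benzyloxy)-5-hydroxy-6-{[2-hydroxy-5-({2-hydroxy-5-[(2-hydroxyphenyl)methyl]phenyl}methyl)phenyl]methyl}-2-phenylchroman-4-one
Product: 16 (2S)-5,7-dihydroxy-6-{[2-hydroxy-5-({2-hydroxy-5-[(2-hydroxyphenyl)methyl]phenyl}methyl)phenyl]methyl}-2-phenylchroman-4-one
Conditions: H2 (1 atm), 10% Pd/C, EtOAc/MeOH, rt
Reagents that add atoms: none
Why: Hydrogenolysis of the aryl benzyl ether is faster than cleavage of the cyclic benzylic C2–O bond or reduction of the chelated C4 ketone, and the diarylmethane CH2 groups are inert.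

Step 9
Reactants: 16 (2S)-5,7-dihydroxy-6-{[2-hydroxy-5-({2-hydroxy-5-[(2-hydroxyphenyl)methyl]phenyl}methyl)phenyl]methyl}-2-phenylchroman-4-one; 17 saligenin (2-(hydroxymethyl)phenol)
Product: 19 sarmentosumin B, via o-quinone methide 18 (not isolated)
Conditions: ZnCl2 (2 equiv), 1,4-dioxane, 80 °C, 17 (1.2 equiv)
Reagents that add atoms: none
Why: The same Zn(II)-mediated o-quinone methide Friedel–Crafts benzylation now has only C8 left on the phloroglucinol ring, ortho to the freed 7-OH, and this ring is far more nucleophilic than the alkylphenol rings of the side chain.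

## Compound list

1 | phloroglucinaldehyde (2,4,6-trihydroxybenzaldehyde) | O=Cc1c(O)cc(O)cc1O | starting material
2 | 4-(benzyloxy)-2,6-dihydroxybenzaldehyde | O=Cc1c(O)cc(OCc2ccccc2)cc1O | intermediate
3 | (R)-3-chloro-1-phenylpropan-1-ol | O[C@H](CCCl)c1ccccc1 | starting material
4 | 4-(benzyloxy)-2-[(1S)-3-chloro-1-phenylpropoxy]-6-hydroxybenzaldehyde | O=Cc1c(O)cc(OCc2ccccc2)cc1O[C@@H](CCCl)c1ccccc1 | intermediate
5 | 4-(benzyloxy)-2-hydroxy-6-[(1S)-3-iodo-1-phenylpropoxy]benzaldehyde | O=Cc1c(O)cc(OCc2ccccc2)cc1O[C@@H](CCI)c1ccccc1 | intermediate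
6 | (2S)-7-(benzyloxy)-5-hydroxy-2-phenylchroman-4-one | O=C1C[C@@H](c2ccccc2)Oc2cc(OCc3ccccc3)cc(O)c21 | intermediate
7 | salicylaldehyde (2-hydroxybenzaldehyde) | O=Cc1ccccc1O | starting material
8 | (3-formyl-4-hydroxyphenyl)boronic acid | OB(O)c1ccc(O)c(C=O)c1 | starting material
9 | N'-[(E)-(2-hydroxyphenyl)methylidene]-4-methylbenzenesulfonohydrazide | Cc1ccc(cc1)S(=O)(=O)N/N=C/c1ccccc1O | intermediate
10 | 2-hydroxy-5-[(2-hydroxyphenyl)methyl]benzaldehyde | O=Cc1cc(Cc2ccccc2O)ccc1O | intermediate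
11 | N'-[(E)-{2-hydroxy-5-[(2-hydroxyphenyl)methyl]phenyl}methylidene]-4-methylbenzenesulfonohydrazide | Cc1ccc(cc1)S(=O)(=O)N/N=C/c1cc(Cc2ccccc2O)ccc1O | intermediate
12 | 2-hydroxy-5-({2-hydroxy-5-[(2-hydroxyphenyl)methyl]phenyl}methyl)benzaldehyde | O=Cc1cc(Cc2cc(Cc3ccccc3O)ccc2O)ccc1O | intermediate
13 | 2-(hydroxymethyl)-4-({2-hydroxy-5-[(2-hydroxyphenyl)methyl]phenyl}methyl)phenol | OCc1cc(Cc2cc(Cc3ccccc3O)ccc2O)ccc1O | intermediate
14 | 4-({2-hydroxy-5-[(2-hydroxyphenyl)methyl]phenyl}methyl)-6-methylidenecyclohexa-2,4-dien-1-one | C=C1C=C(Cc2cc(Cc3ccccc3O)ccc2O)C=CC1=O | intermediate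
15 | (2S)-7-(benzyloxy)-5-hydroxy-6-{[2-hydroxy-5-({2-hydroxy-5-[(2-hydroxyphenyl)methyl]phenyl}methyl)phenyl]methyl}-2-phenylchroman-4-one | O=C1C[C@@H](c2ccccc2)Oc2cc(OCc3ccccc3)c(Cc3cc(Cc4cc(Cc5ccccc5O)ccc4O)ccc3O)c(O)c21 | intermediate
16 | (2S)-5,7-dihydroxy-6-{[2-hydroxy-5-({2-hydroxy-5-[(2-hydroxyphenyl)methyl]phenyl}methyl)phenyl]methyl}-2-phenylchroman-4-one | O=C1C[C@@H](c2ccccc2)Oc2cc(O)c(Cc3cc(Cc4cc(Cc5ccccc5O)ccc4O)ccc3O)c(O)c21 | intermediate
17 | saligenin (2-(hydroxymethyl)phenol) | OCc1ccccc1O | starting material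
18 | 6-methylidenecyclohexa-2,4-dien-1-one | C=C1C=CC=CC1=O | intermediate
19 | sarmentosumin B, (2S)-5,7-dihydroxy-8-[(2-hydroxyphenyl)methyl]-6-{[2-hydroxy-5-({2-hydroxy-5-[(2-hydroxyphenyl)methyl]phenyl}methyl)phenyl]methyl}-2-phenylchroman-4-one | O=C1C[C@@H](c2ccccc2)Oc2c(Cc3ccccc3O)c(O)c(Cc3cc(Cc4cc(Cc5ccccc5O)ccc4O)ccc3O)c(O)c21 | target

## Step count and risks

Total step count: 9. Longest linear sequence: 6 (steps 1, 2, 3, 7, 8, 9 or steps 4, 5, 6, 7, 8, 9).

**Step 3 (key ring closure).** Carbene addition to the electron-rich, doubly ortho-substituted aldehyde may be slow, the iodide may alkylate the catalyst, and base could partly racemise 6 by retro-oxa-Michael opening. The fallback sets out from 4 and comes back at 6, replacing the catalytic acyl anion by a stoichiometric one. Aldehyde 4 is treated with propane-1,3-dithiol and catalytic I2 in CH2Cl2 to give the dithiane 2-{4-(benzyloxy)-2-[(1S)-3-chloro-1-phenylpropoxy]-6-hydroxyphenyl}-1,3-dithiane F1. Its dianion (n-BuLi 2.2 equiv, THF, −78 → −20 °C) closes the ring by displacing chloride to give the spiro-dithiane (2S)-7-(benzyloxy)-2-phenylspiro[chromane-4,2'-[1,3]dithian]-5-ol F2. MeI and CaCO3 in aqueous MeCN then unmask ketone 6.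

**Step 5 (second reductive coupling; step 4 is the same reaction on a simpler substrate).** The ortho-phenoxide hydrazone may decompose unproductively, and boronic acid 8 may protodeboronate before it couples. The fallback sets out from 10 and comes back at 12, replacing the hydrazone by an o-quinone methide precursor. NaBH4 in MeOH reduces 10 to 2-(hydroxymethyl)-4-[(2-hydroxyphenyl)methyl]phenol F3. F3 is then arylated by 8 through boron-assisted 1,4-aryl transfer (Petasis-type addition of the boronate to the o-quinone methide; 3,3'-dibromo-BINOL 20 mol %, 4 Å MS, toluene, 80 °C) to give 12.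

**Step 7 (C6 benzylation).** C6/C8 mixtures, self-condensation of 13 and Lewis-acid racemisation or ring-opening isomerisation of the flavanone are all possible. The fallback sets out from 2 and comes back at 15, fixing the regiochemistry by symmetry before the heterocycle exists.
- The still C2-symmetric aldehyde 2 (in excess) is benzylated with 13 (ZnCl2, dioxane, 60 °C). Only one constitutional isomer is possible: 4-(benzyloxy)-2,6-dihydroxy-3-{[2-hydroxy-5-({2-hydroxy-5-[(2-hydroxyphenyl)methyl]phenyl}methyl)phenyl]methyl}benzaldehyde F4.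
- Mitsunobu reaction with 3 at the less hindered and most acidic aldehyde-flanked OH gives 4-(benzyloxy)-6-[(1S)-3-chloro-1-phenylpropoxy]-2-hydroxy-3-{[2-hydroxy-5-({2-hydroxy-5-[(2-hydroxyphenyl)methyl]phenyl}methyl)phenyl]methyl}benzaldehyde F5. Competition from the three chain phenols is the weak point here.
- NaI exchange to the iodide 4-(benzyloxy)-2-hydroxy-6-[(1S)-3-iodo-1-phenylpropoxy]-3-{[2-hydroxy-5-({2-hydroxy-5-[(2-hydroxyphenyl)methyl]phenyl}methyl)phenyl]methyl}benzaldehyde F6 and NHC cyclisation as in step 3 deliver 15. This route also exposes the stereocentre to ZnCl2 only once.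

## Further compounds

F1 | step 3 | 2-{4-(benzyloxy)-2-[(1S)-3-chloro-1-phenylpropoxy]-6-hydroxyphenyl}-1,3-dithiane | Oc1cc(OCc2ccccc2)cc(O[C@@H](CCCl)c2ccccc2)c1C1SCCCS1
F2 | step 3 | (2S)-7-(benzyloxy)-2-phenylspiro[chromane-4,2'-[1,3]dithian]-5-ol | Oc1cc(OCc2ccccc2)cc2O[C@H](c3ccccc3)CC3(SCCCS3)c12
F3 | step 5 | 2-(hydroxymethyl)-4-[(2-hydroxyphenyl)methyl]phenol | OCc1cc(Cc2ccccc2O)ccc1O
F4 | step 7 | 4-(benzyloxy)-2,6-dihydroxy-3-{[2-hydroxy-5-({2-hydroxy-5-[(2-hydroxyphenyl)methyl]phenyl}methyl)phenyl]methyl}benzaldehyde | O=Cc1c(O)cc(OCc2ccccc2)c(Cc2cc(Cc3cc(Cc4ccccc4O)ccc3O)ccc2O)c1O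
F5 | step 7 | 4-(benzyloxy)-6-[(1S)-3-chloro-1-phenylpropoxy]-2-hydroxy-3-{[2-hydroxy-5-({2-hydroxy-5-[(2-hydroxyphenyl)methyl]phenyl}methyl)phenyl]methyl}benzaldehyde | O=Cc1c(O[C@@H](CCCl)c2ccccc2)cc(OCc2ccccc2)c(Cc2cc(Cc3cc(Cc4ccccc4O)ccc3O)ccc2O)c1O
F6 | step 7 | 4-(benzyloxy)-2-hydroxy-6-[(1S)-3-iodo-1-phenylpropoxy]-3-{[2-hydroxy-5-({2-hydroxy-5-[(2-hydroxyphenyl)methyl]phenyl}methyl)phenyl]methyl}benzaldehyde | O=Cc1c(O[C@@H](CCI)c2ccccc2)cc(OCc2ccccc2)c(Cc2cc(Cc3cc(Cc4ccccc4O)ccc3O)ccc2O)c1O
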